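If I charged more incoming ligand to the starting complex, I expected the complex with one exchanged to form sooner, but I did not know whether more of it stood at the end.

| flask | starting complex | incoming ligand | remark | time |
|---|---|---|---|---|
| dawn | 0.068 M | 0.070 M | run made earlier |  |
| noon | 0.068 M | 2.5 M | run made earlier |  |
| violet | 0.068 M | 0.0600 M |  | 10 d |
| grey | 0.068 M | 0.200 M |  | 10 d |
| red | 0.068 M | 0.600 M |  | 10 d |
| teal | 0.068 M | 2.00 M |  | 10 d |

| run | time / d | complex with one exchanged / % | starting complex / % |
|---|---|---|---|
| dawn | 0.833 | 14.0 | 76.1 |
| dawn | 1.67 | 18.3 | 57.6 |
| dawn | 3.00 | 18.3 | 39.0 |
| dawn | 5.00 | 15.9 | 24.9 |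
| dawn | 10.0 | 10.6 | 12.4 |
| noon | 0.833 | 65.4 | 2.1 |
| noon | 1.67 | 45.3 | 1.9 |
| noon | 3.00 | 24.8 | 0.9 |
| noon | 5.00 | 10.8 | 0.5 |
| noon | 10.0 | 1.5 | 0.3 |

(readings scatter by 0.3 percentage points)

- "hardly changes" means that all values lie within two and a half points (for a concentration: within two and a half percent of the largest)

1. [complex with one exchanged] at the end for violet, grey, red, teal, in this order
2. the course of these numbers from the first flask to the last (rises, then falls / falls, then rises / hardly changes / rises all the way / falls all the way)

I went through the rates that the earlier runs showed. The first dawn reading gave the starting complex a second-order loss constant a = 4.68 /M/d, so its half-life ran from 2.47 d in violet to 0.0740 d in teal; on this rung the flask turns into complex with one exchanged and whatever else forms.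

Next came the ligand path. In noon the complex with one exchanged fell steadily from 1.67 d to 5.00 d, a pseudo-first-order decay, which gave κ = 0.172 /M/d per unit of ligand.

Dawn showed a further drain. Its late fall of 0.0811 /d was faster than the 0.0121 /d of the ligand path. Noon's first reading held less starting complex than dawn's last, so I took this drain to need starting complex, and more ligand to shorten its season.

The last rung held the ligand path against the flask's own time. The ligand level at which κ halves the complex with one exchanged within 10 d is 0.402 M; I called this the crossover concentration c*. Grey lay below it and red above it, so I committed to a row that rises, then falls, with its top near c*.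

The forecast gave 0.0071 M, 0.0034 M, 0.0014 M and 0.001 M, so falls all the way, holding that “More ligand forms the intermediate earlier”, and on this shape it differed from mine.

The flasks ended at 0.00635 M, 0.0124 M, 0.0124 M and 0.00231 M: rises, then falls.

    starting complex + incoming ligand ⇌ leaving ligand + complex with one exchanged (K = 1.00, k = 0.00288 /M/min)
    complex with one exchanged + incoming ligand ⇌ leaving ligand + complex with two exchanged (K = 54.1, k = 1.21 × 10⁻⁴ /M/min)
    starting complex + complex with one exchanged → side product (k = 0.00785 /M/min)

The row turned at 0.36 M, near c*. At the end of violet, the path to side product used the complex with one exchanged 25 times as fast as the forward ligand step, and its half-life by that path, concentrations as charged, was 0.90 d, short against 10 d. In teal, charged above c* and with 94 % of its ligand left, c* gives a half-life of 2.14 d; there the complex with one exchanged fell from 16.3 % at 5.00 d to 3.39 % at 10.0 d.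

(The runs were generated by integration with made-up constants; the scatter is artificial.)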